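The constants below set four clocks in one flask, which you read here from the fastest down.

    gas phase ⇌ dissolved gas, rate k1*(csat - [dissolved gas]) (k1 = 0.00163 /min, csat = 200 mM)
    substrate + dissolved gas ⇌ target (K2 = 40 /M, k2 = 0.00465 /M/min)
    dissolved gas + target → over-reacted product (k3 = 1.63 × 10⁻⁴ /M/min)
    2 substrate → self-condensation product (k4 = 7.11 × 10⁻⁴ /M/min)

substrate 1.2 M; gas phase 200 mM (held); time 8.0 d

- percent here means substrate units held: one self-condensation product counts as two
- where a step has two of a species, its rate is k times that concentration squared, and two are used at each turn
- at the start none of the gas is dissolved
- run time (flask): 8.0 d

- the target standing at 8.0 d, as a percentage of the substrate charged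
- the change that raises the amount of target at 8.0 d, in percent of the substrate charged most ("none" if none brings more than 2 percentage points) (summer / dawn / none)
- amount of target at 8.0 d, in percent of the substrate charged, after dawn

**Fast capture.** In this flask dissolved gas meeting the charged substrate has a half-life of 0.086 d, forward step alone, which is shorter than the 0.295 d in which transfer halves the gap to saturation, so early on you may take transfer as the rate-limiting step.

**Middle clocks.** Self-condensation has a first half-life of 0.407 d by this step alone, and at the start it removes substrate at 2.05 mM/min, faster than the 0.326 mM/min that transfer delivers into an empty solution. Setting these two rates equal gives 0.479 M, the crossover substrate: the [substrate] at which full gas delivery matches the loss to self-condensation. The charge does not enter it.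

**Slow bleed.** Over-reaction at saturated gas has a clock of 21.3 d, longer than the run, so I treat it as a correction. I count the substrate below the crossover as target, 39.9% of the charge, and shrink that over 8.0 d to 27.4%.

**Two changes.** Summer and dawn each lift the crossover to 0.677 M, but summer also doubles the bleed rate, so I commit to dawn and put no figure on it.

**The forecast.** It gives 22.5%, lower than my figure, and chooses dawn with 25.8%, holding that “doubling the saturation concentration lifts the peak more but doubles the late over-reaction”.

**The flask.** The flask gives 20.9%, and 24.2% after dawn, which gains 3.3 percentage points against 1.2 points for summer. Its substrate read 0.322 M at 0.800 d, already below the crossover. In the neighbour flask charged with 2.0 M, the crossover is still 0.479 M, now 23.9% of the charge instead of 39.9%, and that flask stands at 14.1%, which is 0.282 M of target against 0.251 M in the first flask.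

Its constants are those of an exercise; no experiment stands behind them.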